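**Retrosynthetic overview**
1. Target ⇐ acetonide/silyl ether ⇐ vinyl triflate: the C-3 carbonyl left by the cyclisation is erased, giving the C-2=C-3 alkene.
2. Key disconnection C-1–C-2: a polyketide-type intramolecular aldol addition (methyl-ketone enolate onto the C-1 ketone) closes the ring and sets the tertiary C-1 carbinol in the same event.
3. Acyclic 2,6-diketone ⇐ C-1–C-1′ bond: β-oxido organolithium from an (S)-epoxide plus a morpholine amide derived from 2-deoxy-D-ribose (supplies C-4 and C-5).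
4. (S)-Epoxide ⇐ (9Z)-hexadec-9-enal by Corey–Chaykovsky methylenation and hydrolytic kinetic resolution (supplies C-2′).
5. Ring order: one carbocycle only, formed in step 9.

Assumption: the ring is presumed to arise in Nature from a palmitoleoyl-primed polyketide by intramolecular aldol closure onto the C-1 ketone with the aldol oxygen retained; locants C-1…C-6 and C-1′… are those of the target; (9Z)-hexadec-9-enal (pheromone grade) is taken as commercial.

**Route**

Step 1
Reactants: 1 2-deoxy-D-ribose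
Product: 2 2-deoxy-3,4-O-isopropylidene-D-erythro-pentopyranose (lactol, anomers)
Conditions: 2-methoxypropene (1.3 eq), PPTS (cat.), DMF, 0 °C
Reagents that add atoms: 2-methoxypropene, COC(C)=C
Why: acid-catalysed acetal exchange (acetonide formation) takes the cis-3,4-diol of the pyranose while C-1 and O-5 stay tied in the lactol; both stereocentres (later C-5 and C-4) come unchanged from the sugar.

Step 2
Reactants: 2 2-deoxy-3,4-O-isopropylidene-D-erythro-pentopyranose
Product: 3 2-deoxy-3,4-O-isopropylidene-D-erythro-pentono-1,5-lactone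
Conditions: TEMPO (10 mol%), PhI(OAc)2 (1.3 eq), CH2Cl2, rt
Reagents that add atoms: none
Why: TEMPO/oxoammonium oxidation of the lactol to the δ-lactone; no stereocentre is touched.

Step 3
Reactants: 3 2-deoxy-3,4-O-isopropylidene-D-erythro-pentono-1,5-lactone
Product: 4 2-[(4S,5R)-5-(hydroxymethyl)-2,2-dimethyl-1,3-dioxolan-4-yl]-1-(morpholin-4-yl)ethan-1-one
Conditions: morpholine (3 eq), toluene, 60 °C
Reagents that add atoms: morpholine, C1COCCN1
Why: lactone aminolysis gives the open-chain tertiary amide (an acyl donor that takes one organolithium only) and frees the primary alcohol.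

Step 4
Reactants: 4 2-[(4S,5R)-5-(hydroxymethyl)-2,2-dimethyl-1,3-dioxolan-4-yl]-1-(morpholin-4-yl)ethan-1-one
Product: 6 2-[(4S,5R)-5-ethynyl-2,2-dimethyl-1,3-dioxolan-4-yl]-1-(morpholin-4-yl)ethan-1-one, via aldehyde 5 (not isolated)
Conditions: TEMPO (10 mol%), PhI(OAc)2, CH2Cl2, rt; crude 5, dimethyl (1-diazo-2-oxopropyl)phosphonate, K2CO3, MeOH, 0 °C
Reagents that add atoms: dimethyl (1-diazo-2-oxopropyl)phosphonate (Ohira–Bestmann reagent), CC(=O)C(=[N+]=[N-])P(=O)(OC)OC
Why: TEMPO oxidation then Seyferth–Gilbert homologation (Ohira–Bestmann variant) turns CH2OH into a terminal alkyne, the masked acetyl that becomes C-3/C-2; it is run cold so the α-alkoxy aldehyde centre does not epimerise.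

Step 5
Reactants: 6 2-[(4S,5R)-5-ethynyl-2,2-dimethyl-1,3-dioxolan-4-yl]-1-(morpholin-4-yl)ethan-1-one
Product: 7 2-[(4S,5S)-5-acetyl-2,2-dimethyl-1,3-dioxolan-4-yl]-1-(morpholin-4-yl)ethan-1-one
Conditions: Ph3PAuNTf2 (2 mol%), H2O (5 eq), 1,4-dioxane, 40 °C
Reagents that add atoms: water, O
Why: gold(I)-catalysed Markovnikov hydration of the terminal alkyne gives the methyl ketone; near-neutral conditions leave the acetonide and the α-centre alone.

Step 6
Reactants: 8 (9Z)-hexadec-9-enal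
Product: 9 rac-2-[(8Z)-pentadec-8-en-1-yl]oxirane
Conditions: Me3S+ I−, KOt-Bu, DMSO/THF, 0 °C
Reagents that add atoms: trimethylsulfonium iodide, C[S+](C)C.[I-]
Why: Corey–Chaykovsky epoxidation: dimethylsulfonium methylide adds to the aldehyde and closes the epoxide; the new centre is racemic at this stage.

Step 7
Reactants: 9 rac-2-[(8Z)-pentadec-8-en-1-yl]oxirane
Product: 10 (2S)-2-[(8Z)-pentadec-8-en-1-yl]oxirane
Conditions: (S,S)-(salen)Co(III)OAc (0.5 mol%), H2O (0.55 eq), THF, 0 °C→rt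
Reagents that add atoms: none
Why: Jacobsen hydrolytic kinetic resolution hydrolyses the (R)-epoxide and leaves the (S)-epoxide (≤50 %, >99 % ee), which fixes C-2′.

Step 8
Reactants: 7 2-[(4S,5S)-5-acetyl-2,2-dimethyl-1,3-dioxolan-4-yl]-1-(morpholin-4-yl)ethan-1-one + 10 (2S)-2-[(8Z)-pentadec-8-en-1-yl]oxirane
Product: 13 1-[(4S,5S)-5-acetyl-2,2-dimethyl-1,3-dioxolan-4-yl]-(4S,12Z)-4-(triethylsilyloxy)nonadec-12-en-2-one, via lithium enolate 11 (not isolated), via β-oxido organolithium 12 (not isolated)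
Conditions: 7, LiHMDS (1.05 eq), THF, −78 °C; 10, Li powder, DTBB (5 mol%), THF, −78 °C; combine, −78→−40 °C; TESCl (2.5 eq), −78→0 °C; 0.5 M citric acid, 0 °C
Reagents that add atoms: chlorotriethylsilane, CC[Si](CC)(CC)Cl
Why: arene-catalysed reductive lithiation opens the epoxide at the CH2–O bond to the primary organolithium, which acylates once on the morpholine amide (stable tetrahedral adduct) while the methyl ketone is shielded as its enolate; TESCl caps the C-2′ alkoxide and the acid wash hydrolyses the enol silane and the aminal, with C-2′ and the dioxolane centres untouched.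

Step 9
Reactants: 13 1-[(4S,5S)-5-acetyl-2,2-dimethyl-1,3-dioxolan-4-yl]-(4S,12Z)-4-(triethylsilyloxy)nonadec-12-en-2-one
Product: 15 (3S,5S,6S)-3-hydroxy-5,6-(isopropylidenedioxy)-3-[(2S,10Z)-2-(triethylsilyloxy)heptadec-10-en-1-yl]cyclohex-1-en-1-yl trifluoromethanesulfonate, via lithium aldolate 14 (not isolated)
Conditions: LiHMDS (1.1 eq), THF, −78→−40 °C; LiHMDS (1.3 eq), −78 °C; Comins' reagent (1.2 eq), −78→−20 °C
Reagents that add atoms: N-(5-chloropyridin-2-yl)bis(trifluoromethanesulfonyl)imide (Comins' reagent), FC(F)(F)S(=O)(=O)N(c1ccc(Cl)cn1)S(=O)(=O)C(F)(F)F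
Why: intramolecular aldol addition [6-(enolendo)-exo-trig], as in polyketide ring closure: the kinetic methyl-ketone enolate, chelated to O-4 so that O-5 is axial, attacks the C-1 ketone on a chair with the side chain equatorial and the new alkoxide axial and Li-bridged to O-5, which sets C-1 cis to both ring oxygens; a second equivalent of base then forms the alkoxide–enolate dianion on the C-2 side and O-triflation gives the enol triflate without β-elimination.

Step 10
Reactants: 15 (3S,5S,6S)-3-hydroxy-5,6-(isopropylidenedioxy)-3-[(2S,10Z)-2-(triethylsilyloxy)heptadec-10-en-1-yl]cyclohex-1-en-1-yl trifluoromethanesulfonate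
Product: 16 (1S,4R,5S)-4,5-(isopropylidenedioxy)-1-[(2S,10Z)-2-(triethylsilyloxy)heptadec-10-en-1-yl]cyclohex-2-en-1-ol
Conditions: Pd(OAc)2 (5 mol%), PPh3 (10 mol%), Bu3N (3 eq), HCO2H (2 eq), DMF, 60 °C
Reagents that add atoms: none
Why: palladium-catalysed formate reduction of the vinyl triflate replaces OTf by H and leaves the C-2=C-3 alkene; the stereocentres and the isolated Z-alkene are not touched (the C-4 descriptor changes only because of CIP priorities).

Step 11
Reactants: 16 (1S,4R,5S)-4,5-(isopropylidenedioxy)-1-[(2S,10Z)-2-(triethylsilyloxy)heptadec-10-en-1-yl]cyclohex-2-en-1-ol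
Product: 17 (1R,4R,5S)-1-[(2S,10Z)-2-hydroxyheptadec-10-en-1-yl]cyclohex-2-ene-1,4,5-triol
Conditions: AcOH/H2O (4:1), 40 °C
Reagents that add atoms: none
Why: mild acid hydrolysis removes the TES ether and the acetonide together; weak acid avoids ionising the tertiary allylic alcohol.

**Compound list**
1 | 2-deoxy-D-ribose (open-chain form shown) | O=CC[C@H](O)[C@H](O)CO | starting material
2 | 2-deoxy-3,4-O-isopropylidene-D-erythro-pentopyranose | OC1C[C@@H]2OC(C)(C)O[C@@H]2CO1 | intermediate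
3 | 2-deoxy-3,4-O-isopropylidene-D-erythro-pentono-1,5-lactone | O=C1C[C@@H]2OC(C)(C)O[C@@H]2CO1 | intermediate
4 | 2-[(4S,5R)-5-(hydroxymethyl)-2,2-dimethyl-1,3-dioxolan-4-yl]-1-(morpholin-4-yl)ethan-1-one | O=C(C[C@@H]1OC(C)(C)O[C@@H]1CO)N1CCOCC1 | intermediate
5 | (4S,5S)-2,2-dimethyl-5-[2-(morpholin-4-yl)-2-oxoethyl]-1,3-dioxolane-4-carbaldehyde | O=C(C[C@@H]1OC(C)(C)O[C@@H]1C=O)N1CCOCC1 | intermediate (not isolated)
6 | 2-[(4S,5R)-5-ethynyl-2,2-dimethyl-1,3-dioxolan-4-yl]-1-(morpholin-4-yl)ethan-1-one | O=C(C[C@@H]1OC(C)(C)O[C@@H]1C#C)N1CCOCC1 | intermediate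
7 | 2-[(4S,5S)-5-acetyl-2,2-dimethyl-1,3-dioxolan-4-yl]-1-(morpholin-4-yl)ethan-1-one | O=C(C[C@@H]1OC(C)(C)O[C@@H]1C(C)=O)N1CCOCC1 | intermediate
8 | (9Z)-hexadec-9-enal | CCCCCC/C=C\CCCCCCCC=O | starting material
9 | rac-2-[(8Z)-pentadec-8-en-1-yl]oxirane | CCCCCC/C=C\CCCCCCCC1CO1 | intermediate
10 | (2S)-2-[(8Z)-pentadec-8-en-1-yl]oxirane | CCCCCC/C=C\CCCCCCC[C@H]1CO1 | intermediate
11 | lithium enolate of 7: lithium 1-{(4S,5S)-2,2-dimethyl-5-[2-(morpholin-4-yl)-2-oxoethyl]-1,3-dioxolan-4-yl}ethen-1-olate | O=C(C[C@@H]1OC(C)(C)O[C@@H]1C(=C)O[Li])N1CCOCC1 | intermediate (not isolated)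
12 | lithium (10Z)-1-lithioheptadec-10-en-2-olate (C–O stereocentre as in 10) | CCCCCC/C=C\CCCCCCC[C@H](O[Li])C[Li] | intermediate (not isolated)
13 | 1-[(4S,5S)-5-acetyl-2,2-dimethyl-1,3-dioxolan-4-yl]-(4S,12Z)-4-(triethylsilyloxy)nonadec-12-en-2-one | CCCCCC/C=C\CCCCCCC[C@H](O[Si](CC)(CC)CC)CC(=O)C[C@@H]1OC(C)(C)O[C@@H]1C(C)=O | intermediate
14 | lithium alkoxide of (2S,3S,5S)-5-hydroxy-2,3-(isopropylidenedioxy)-5-[(2S,10Z)-2-(triethylsilyloxy)heptadec-10-en-1-yl]cyclohexan-1-one | CCCCCC/C=C\CCCCCCC[C@H](O[Si](CC)(CC)CC)C[C@]1(O[Li])CC(=O)[C@@H](OC(C)(C)O2)[C@@H]2C1 | intermediate (not isolated)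
15 | (3S,5S,6S)-3-hydroxy-5,6-(isopropylidenedioxy)-3-[(2S,10Z)-2-(triethylsilyloxy)heptadec-10-en-1-yl]cyclohex-1-en-1-yl trifluoromethanesulfonate | CCCCCC/C=C\CCCCCCC[C@H](O[Si](CC)(CC)CC)C[C@]1(O)C=C(OS(=O)(=O)C(F)(F)F)[C@@H](OC(C)(C)O2)[C@@H]2C1 | intermediate
16 | (1S,4R,5S)-4,5-(isopropylidenedioxy)-1-[(2S,10Z)-2-(triethylsilyloxy)heptadec-10-en-1-yl]cyclohex-2-en-1-ol | CCCCCC/C=C\CCCCCCC[C@H](O[Si](CC)(CC)CC)C[C@]1(O)C=C[C@@H](OC(C)(C)O2)[C@@H]2C1 | intermediate
17 | (1R,4R,5S)-1-[(2S,10Z)-2-hydroxyheptadec-10-en-1-yl]cyclohex-2-ene-1,4,5-triol | CCCCCC/C=C\CCCCCCC[C@H](O)C[C@]1(O)C=C[C@@H](O)[C@@H](O)C1 | target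

**Step count and risks**
Total: 11 steps. Longest linear sequence: 9 steps (1 → 17 through steps 1–5 and 8–11); the side branch 8 → 10 is 2 steps.

Step 9 (most likely to fail). Risks are enolisation at the wrong α-carbon, retro-aldol or elimination of the ketol, the C-1 epimer if chelation is weak, and O-triflation of the alkoxide. The fallback sets out from 2 and comes back at 17. Methylmagnesium bromide opens lactol 2 to the methyl carbinol diol F6. Swern oxidation of both hydroxyls gives keto aldehyde F7. Piperidinium acetate closes the ring by intramolecular aldol condensation (methyl onto aldehyde) to enone F8. Organolithium 12, made as in step 8 and transmetalated with CeCl3, adds to the ketone from the face opposite the acetonide to give tertiary alcohol F9. Aqueous acetic acid as in step 11 then gives 17.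

Step 8. Risks are β-elimination or wrong-site opening in the reductive lithiation, attack on the enolate-masked ketone, and over-addition. The fallback sets out from 10 and 6 and comes back at 13. Sodium benzenesulfinate opens 10 at the terminal carbon (DMF/H2O, 90 °C) to hydroxy sulfone F2. TESCl/imidazole gives silyl ether sulfone F3. Its α-lithio derivative (n-BuLi, after LiHMDS has taken the alkyne proton of 6) is acylated by amide 6 to keto sulfone F4. SmI2 cleaves the C–S bond to alkynyl ketone F5. Gold-catalysed hydration as in step 5 gives 13.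

Step 4. The risk is epimerisation of the cis-dioxolane aldehyde under K2CO3/MeOH. The fallback sets out from 4 and comes back at 7. After the same oxidation to 5, MeTi(Oi-Pr)3 (aldehyde-selective, non-basic, inert to the amide) gives secondary alcohol F1. Dess–Martin periodinane oxidises it to 7, so step 5 is no longer needed.

**Further compounds**
F1 | step 4 | 2-[(4S,5R)-5-(1-hydroxyethyl)-2,2-dimethyl-1,3-dioxolan-4-yl]-1-(morpholin-4-yl)ethan-1-one (carbinol epimers) | O=C(C[C@@H]1OC(C)(C)O[C@@H]1C(C)O)N1CCOCC1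
F2 | step 8 | (2S,10Z)-1-(benzenesulfonyl)heptadec-10-en-2-ol | CCCCCC/C=C\CCCCCCC[C@H](O)CS(=O)(=O)c1ccccc1
F3 | step 8 | triethyl{[(2S,10Z)-1-(benzenesulfonyl)heptadec-10-en-2-yl]oxy}silane | CCCCCC/C=C\CCCCCCC[C@H](O[Si](CC)(CC)CC)CS(=O)(=O)c1ccccc1
F4 | step 8 | (4S,12Z)-3-(benzenesulfonyl)-1-[(4S,5R)-5-ethynyl-2,2-dimethyl-1,3-dioxolan-4-yl]-4-(triethylsilyloxy)nonadec-12-en-2-one (C-3 epimers) | CCCCCC/C=C\CCCCCCC[C@H](O[Si](CC)(CC)CC)C(C(=O)C[C@@H]1OC(C)(C)O[C@@H]1C#C)S(=O)(=O)c1ccccc1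
F5 | step 8 | (4S,12Z)-1-[(4S,5R)-5-ethynyl-2,2-dimethyl-1,3-dioxolan-4-yl]-4-(triethylsilyloxy)nonadec-12-en-2-one | CCCCCC/C=C\CCCCCCC[C@H](O[Si](CC)(CC)CC)CC(=O)C[C@@H]1OC(C)(C)O[C@@H]1C#C
F6 | step 9 | 1-[(4S,5R)-5-(hydroxymethyl)-2,2-dimethyl-1,3-dioxolan-4-yl]propan-2-ol (carbinol epimers) | CC(O)C[C@@H]1OC(C)(C)O[C@@H]1CO
F7 | step 9 | (4S,5S)-2,2-dimethyl-5-(2-oxopropyl)-1,3-dioxolane-4-carbaldehyde | CC(=O)C[C@@H]1OC(C)(C)O[C@@H]1C=O
F8 | step 9 | (4R,5S)-4,5-(isopropylidenedioxy)cyclohex-2-en-1-one | O=C1C=C[C@@H](OC(C)(C)O2)[C@@H]2C1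
F9 | step 9 | (1R,4R,5S)-1-[(2S,10Z)-2-hydroxyheptadec-10-en-1-yl]-4,5-(isopropylidenedioxy)cyclohex-2-en-1-ol | CCCCCC/C=C\CCCCCCC[C@H](O)C[C@]1(O)C=C[C@@H](OC(C)(C)O2)[C@@H]2C1
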